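I read every flask at 6.0 h, so I want to know where each one stands in its own course by then.

| flask | starting material | free catalyst | temperature | remark | time |
|---|---|---|---|---|---|
| Wednesday's | 0.050 M | 35 µM | 48 °C | run made earlier |  |
| Tuesday's | 0.050 M | 55 µM | 64 °C | run made earlier |  |
| maple | 0.050 M | 25 µM | 55 °C |  | 6.0 h |
| larch | 0.050 M | 25 µM | 70 °C |  | 6.0 h |
| oak | 0.050 M | 25 µM |  | at 70 °C until 3.0 h, from then on at 40 °C | 6.0 h |
| alder | 0.050 M | 25 µM | 40 °C |  | 6.0 h |

- Wednesday's (time / h: target / %, starting material / %): 0.417: 11, 90; 0.667: 6, 89; 1.00: 16, 88; 2.00: 18, 66; 3.00: 23, 50; 5.00: 19, 25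
- Tuesday's (time / h: target / %, starting material / %): 0.500: 26, 50; 1.00: 22, 19; 1.50: 11, 0; 2.00: 5, 0; 2.50: 5, 0; 3.00: 1, 0

(readings scatter by 2 percentage points)

* the flask that comes out highest in amount of target, in percent of the starting material charged, or "all alike" when all lie within 1.5 percentage points (maple / larch / oak / alder / all alike)
* target at the end, in percent of the starting material charged, maple
* target at the end, in percent of the starting material charged, larch
* target at the end, in percent of the starting material charged, oak
* target at the end, in percent of the starting material charged, alder



The target is the small thing here, a difference between what is made and what is lost, so I reckon the large thing first, the starting material. In Wednesday's run it falls from 88% at 1.00 h to 25% at 5.00 h, and I treat that fall as steady. This gives a turnover frequency w, the starting material used per catalyst charged per hour, of 225 h⁻¹. Tuesday's first reading gives 909 h⁻¹, which is 4.04 times as much for the step from 48 °C to 64 °C, so I read an activation energy of 78.6 kJ mol⁻¹. At 40 °C that puts w at 106 h⁻¹.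

My measure is the clearing time τ, the charge of starting material divided by what the catalyst turns over in an hour, which for alder is 18.8 h.

Now the ladder, from the shortest time up. Once Tuesday's starting material reads 0%, its target drops from 11% to 5%, to about half, in 0.500 h. Larch has τ of 1.35 h, which puts its reading 4.65 h past τ, far longer than that halving. Oak shares that τ, which ends before its change at 3.0 h, so I expect cooling to find little target to keep. Maple has τ of 4.75 h, which is 1.25 h shorter than the time of reading, but τ comes from a steady fall, so I do not take it as the end of maple's supply. Alder reaches 31.9% of its τ when read, so I expect 68.1% of its starting material still to stand; its τ is longer than the time of reading, while those of maple and larch are shorter.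

The forecast names alder, with 13% for maple, 1% for larch, 5% for oak and 17% for alder: “Alder is likely highest, but narrowly over maple”. I agree on the flask.

The flasks give 6.66% in maple, 0% in larch, 0.241% in oak and 18.3% in alder, so alder is highest, and maple lies 6.3 percentage points under the forecast.

    catalyst intermediate → free catalyst + target (k = 147 h⁻¹, Ea = 77.0 kJ mol⁻¹)
    starting material + free catalyst ⇌ catalyst intermediate (K = 100 M⁻¹, k = 4.46 × 10⁵ M⁻¹ h⁻¹, Ea = 39.0 kJ mol⁻¹, ΔH = −8.00 kJ mol⁻¹)
    free catalyst + target → spent catalyst (k = 5.33 M⁻¹ h⁻¹, Ea = 54.0 kJ mol⁻¹)
    target → over-reaction product (k = 0.236 h⁻¹, Ea = 94.0 kJ mol⁻¹)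
    (constants at 40 °C)

Alder ends with 65% of its starting material unbound, so 35.0% has gone against my 31.9%. Its neighbour charged with 0.020 M gets τ of 7.54 h from the same w, so I reckon 79.6% gone by the reading. That neighbour shows 60.3% gone and target at 30.5%. Catalyst intermediate stands at 73.0% of the catalyst charged in alder and at 40.8% in the neighbour.

The earlier runs and the new flask are calculated from invented constants; noise was put on by code.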